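## Retrosynthetic overview

1. The target comes from its 3-O-TBS ether. A Wittig disconnection at C11=C12 splits that ether into an ε-side C25 phosphonium salt and a β-side C15 keto-enal (C8 ketone, C11 aldehyde, C19 laurate).
2. The keto-enal, a 1,4-dicarbonyl with dissonant polarity, is an oxidatively opened 2,3-disubstituted furan. Key C7–C8 bond: C2-lithiated 3-furanmethanol (a latent acyl anion: furan C2 becomes the C8 carbonyl, and the same ring brings C9–C11 and C19–O) plus the β-ring allylic chloride. The laurate is added in the same flask.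
3. The β-ring chloride comes from (4R,6R)-actinol by silylation, methylenation and ene-type chlorination; the C3 stereocentre is bought.
4. The C25 salt comes from a C15 ε-salt and the C10 dialdehyde. The C15 salt comes from (R)-α-ionone by vinyl Grignard addition, C3' allylic oxidation and CBS reduction (sets 3'R; 6'R is bought).
5. Rings: none is built. The β ring comes from actinol, the ε ring from α-ionone, and the furan ring is only opened.

Assumption: (4R,6R)-actinol and fermentation-grade (R)-α-ionone (both at least 98% ee) are taken as purchasable; all other inputs are bulk chemicals.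

## Route

Step 1
Reactants: 1 (4R,6R)-4-hydroxy-2,2,6-trimethylcyclohexan-1-one ((4R,6R)-actinol)
Product: 2 (4R,6R)-4-[(tert-butyldimethylsilyl)oxy]-2,2,6-trimethylcyclohexan-1-one
Conditions: TBSCl, imidazole, DMF, rt
Reagents that add atoms: tert-butyldimethylsilyl chloride, CC(C)(C)[Si](C)(C)Cl
Why: Standard silyl ether formation (silylation of a secondary alcohol) protects the only hydroxyl before the strongly basic steps and touches no stereocentre.

Step 2
Reactants: 2 (4R,6R)-4-[(tert-butyldimethylsilyl)oxy]-2,2,6-trimethylcyclohexan-1-one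
Product: 3 tert-butyldimethyl{[(1R,3R)-3,5,5-trimethyl-4-methylidenecyclohexyl]oxy}silane
Conditions: CH3PPh3Br, KOC(CH3)3, toluene, 100 °C
Reagents that add atoms: methyltriphenylphosphonium bromide, C[P+](c1ccccc1)(c1ccccc1)c1ccccc1.[Br-]
Why: Wittig methylenation under forcing conditions suited to hindered ketones installs C7 as an exocyclic methylene, and any epimerization at the methyl-bearing carbon is harmless because that carbon becomes sp2 in step 3.

Step 3
Reactants: 3 tert-butyldimethyl{[(1R,3R)-3,5,5-trimethyl-4-methylidenecyclohexyl]oxy}silane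
Product: 4 tert-butyl{[(1R)-4-(chloromethyl)-3,5,5-trimethylcyclohex-3-en-1-yl]oxy}dimethylsilane
Conditions: Ca(OCl)2, CO2 (solid), CH2Cl2/H2O, 0 °C
Reagents that add atoms: calcium hypochlorite, [Ca+2].[O-]Cl.[O-]Cl
Why: Ene-type allylic chlorination by HOCl puts chlorine on the exocyclic CH2 and removes the only available allylic hydrogen (the other neighbour is quaternary), so the double bond moves into the ring as the tetrasubstituted C5=C6 alkene and C7 becomes a primary allylic chloride.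

Step 4
Reactants: 4 tert-butyl{[(1R)-4-(chloromethyl)-3,5,5-trimethylcyclohex-3-en-1-yl]oxy}dimethylsilane; 5 furan-3-ylmethanol; 6 dodecanoyl chloride
Product: 9 [2-({(4R)-4-[(tert-butyldimethylsilyl)oxy]-2,6,6-trimethylcyclohex-1-en-1-yl}methyl)furan-3-yl]methyl dodecanoate, via dilithio-3-furanmethanol 7 (not isolated), via lithium alkoxide 8 (not isolated)
Conditions: 5, n-BuLi (2.1 equiv), THF, −78 → 0 °C; then 4, DMPU, −40 °C → rt; then 6, 0 °C
Reagents that add atoms: none
Why: Alkoxide-directed C2 lithiation gives dianion 7, whose furyl carbanion is a masked acyl anion (furan C2 is later unveiled as the C8 carbonyl) and displaces the allylic chloride in an SN2 alkylation that forms the polarity-reversed C7–C8 bond, after which the surviving lithium alkoxide 8 is O-acylated in the same flask by the acid chloride.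

Step 5
Reactants: 9 [2-({(4R)-4-[(tert-butyldimethylsilyl)oxy]-2,6,6-trimethylcyclohex-1-en-1-yl}methyl)furan-3-yl]methyl dodecanoate
Product: 11 (2E)-2-({(4R)-4-[(tert-butyldimethylsilyl)oxy]-2,6,6-trimethylcyclohex-1-en-1-yl}acetyl)-4-oxobut-2-en-1-yl dodecanoate, via cis-enedione 10 (not isolated)
Conditions: NBS (1.05 equiv), NaHCO3, acetone/H2O (10:1), −20 °C; then I2 (2 mol%), CH2Cl2, rt
Reagents that add atoms: water, O
Why: NBS-mediated oxidative furan ring opening (bromination at C5, hydration at C2, collapse of the dihydrofuran) unmasks the C8 ketone and C11 aldehyde as cis-enedione 10, the furan being far more nucleophilic than the hindered tetrasubstituted alkene, and iodine-catalysed equilibration then gives the more stable trans-enedione, which fixes the 9E geometry.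

Step 6
Reactants: 12 (3E)-4-[(1R)-2,6,6-trimethylcyclohex-2-en-1-yl]but-3-en-2-one ((R)-α-ionone)
Product: 13 (4E)-3-methyl-5-[(1R)-2,6,6-trimethylcyclohex-2-en-1-yl]penta-1,4-dien-3-ol
Conditions: CH2=CHMgBr, THF, −20 → 0 °C; aq NH4Cl
Reagents that add atoms: vinylmagnesium bromide, C=C[Mg]Br
Why: Grignard 1,2-addition to the enone carbonyl gives the tertiary bis-allylic alcohol as a 1:1 epimer mixture at the new carbinol carbon, which is irrelevant because that carbon becomes sp2 in step 9.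

Step 7
Reactants: 13 (4E)-3-methyl-5-[(1R)-2,6,6-trimethylcyclohex-2-en-1-yl]penta-1,4-dien-3-ol
Product: 14 (4R)-4-[(1E)-3-hydroxy-3-methylpenta-1,4-dien-1-yl]-3,5,5-trimethylcyclohex-2-en-1-one
Conditions: Pd(OH)2/C (5 mol%), t-BuOOH (5 equiv), K2CO3, CH2Cl2, 0 °C → rt
Reagents that add atoms: tert-butyl hydroperoxide, CC(C)(C)OO
Why: Allylic C–H oxidation by a tert-butylperoxy radical chain attacks the only unhindered ring allylic methylene (C3') to give the ring enone, while the doubly allylic C6'–H is shielded by the gem-dimethyl group and the side chain and the mild heterogeneous base leaves C6' unepimerized.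

Step 8
Reactants: 14 (4R)-4-[(1E)-3-hydroxy-3-methylpenta-1,4-dien-1-yl]-3,5,5-trimethylcyclohex-2-en-1-one
Product: 15 (1R,4R)-4-[(1E)-3-hydroxy-3-methylpenta-1,4-dien-1-yl]-3,5,5-trimethylcyclohex-2-en-1-ol
Conditions: (S)-2-methyl-CBS-oxazaborolidine (20 mol%), catecholborane (3 equiv), toluene, −78 °C; then MeOH; aq NaOH wash
Reagents that add atoms: none
Why: Corey–Bakshi–Shibata reduction with the (S)-catalyst treats the alkenyl side of the ring enone as the large group and delivers hydride under reagent control to give the (3'R) allylic alcohol trans to the C6' side chain, catecholborane at −78 °C sparing the alkenes, and the minor cis diastereomer is removed by chromatography.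

Step 9
Reactants: 15 (1R,4R)-4-[(1E)-3-hydroxy-3-methylpenta-1,4-dien-1-yl]-3,5,5-trimethylcyclohex-2-en-1-ol
Product: 16 {(2E,4E)-5-[(1R,4R)-4-hydroxy-2,6,6-trimethylcyclohex-2-en-1-yl]-3-methylpenta-2,4-dien-1-yl}triphenylphosphonium bromide
Conditions: PPh3·HBr (1.0 equiv), CH2Cl2, 0 °C
Reagents that add atoms: triphenylphosphine hydrobromide, [Br-].[PH+](c1ccccc1)(c1ccccc1)c1ccccc1
Why: SN1-type allylic transposition, in which the tertiary bis-allylic alcohol ionizes to a pentadienyl cation that PPh3 captures at the unhindered terminus to give the conjugated (E)-dienyl phosphonium salt, while the secondary ring allylic alcohol ionizes far more slowly and stays free.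

Step 10
Reactants: 16 {(2E,4E)-5-[(1R,4R)-4-hydroxy-2,6,6-trimethylcyclohex-2-en-1-yl]-3-methylpenta-2,4-dien-1-yl}triphenylphosphonium bromide; 17 (2E,4E,6E)-2,7-dimethylocta-2,4,6-trienedial
Product: 19 (2E,4E,6E,8E,10E,12E)-13-[(1R,4R)-4-hydroxy-2,6,6-trimethylcyclohex-2-en-1-yl]-2,7,11-trimethyltrideca-2,4,6,8,10,12-hexaenal, via C15 ylide 18 (not isolated)
Conditions: NaOCH3, CH2Cl2/CH3OH, −10 °C → rt, 17 (2 equiv); crystallization
Reagents that add atoms: none
Why: Wittig olefination of the semi-stabilized ylide with one aldehyde group of the excess dialdehyde forms the C11'=C12' bond, and the all-E hexaenal is isolated by crystallization while minor Z isomers stay in the mother liquor.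

Step 11
Reactants: 19 (2E,4E,6E,8E,10E,12E)-13-[(1R,4R)-4-hydroxy-2,6,6-trimethylcyclohex-2-en-1-yl]-2,7,11-trimethyltrideca-2,4,6,8,10,12-hexaenal
Product: 20 (2E,4E,6E,8E,10E,12E)-13-[(1R,4R)-4-hydroxy-2,6,6-trimethylcyclohex-2-en-1-yl]-2,7,11-trimethyltrideca-2,4,6,8,10,12-hexaen-1-ol
Conditions: NaBH4, EtOH/THF, 0 °C
Reagents that add atoms: none
Why: Hydride 1,2-reduction of the polyenal by NaBH4 gives the primary polyenylic alcohol and creates no stereocentre.

Step 12
Reactants: 20 (2E,4E,6E,8E,10E,12E)-13-[(1R,4R)-4-hydroxy-2,6,6-trimethylcyclohex-2-en-1-yl]-2,7,11-trimethyltrideca-2,4,6,8,10,12-hexaen-1-ol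
Product: 21 {(2E,4E,6E,8E,10E,12E)-13-[(1R,4R)-4-hydroxy-2,6,6-trimethylcyclohex-2-en-1-yl]-2,7,11-trimethyltrideca-2,4,6,8,10,12-hexaen-1-yl}triphenylphosphonium bromide
Conditions: PPh3·HBr (1.0 equiv), CH2Cl2, 0 °C
Reagents that add atoms: triphenylphosphine hydrobromide, [Br-].[PH+](c1ccccc1)(c1ccccc1)c1ccccc1
Why: SN1-type phosphonium salt formation, in which the primary polyenylic alcohol ionizes to a highly delocalized polyenyl cation that PPh3 captures at the terminal carbon, again much faster than any ionization of the secondary ring allylic alcohol.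

Step 13
Reactants: 21 {(2E,4E,6E,8E,10E,12E)-13-[(1R,4R)-4-hydroxy-2,6,6-trimethylcyclohex-2-en-1-yl]-2,7,11-trimethyltrideca-2,4,6,8,10,12-hexaen-1-yl}triphenylphosphonium bromide; 11 (2E)-2-({(4R)-4-[(tert-butyldimethylsilyl)oxy]-2,6,6-trimethylcyclohex-1-en-1-yl}acetyl)-4-oxobut-2-en-1-yl dodecanoate
Product: 23 (3R,3'R,6'R)-3-[(tert-butyldimethylsilyl)oxy]-3'-hydroxy-8-oxo-7,8-dihydro-β,ε-caroten-19-yl dodecanoate, via C25 ylide 22 (not isolated)
Conditions: 1,2-epoxybutane (excess), i-PrOH, 60 °C, dark, argon; crystallization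
Reagents that add atoms: none
Why: Wittig olefination without added base, in which bromide opens the epoxide to an alkoxide that generates the ylide in low stationary concentration, so that it condenses with the aldehyde (far more reactive than the hindered ketone) to form C11=C12 without harming the laurate or the enolizable C7 methylene, and the all-E isomer is isolated by crystallization.

Step 14
Reactants: 23 (3R,3'R,6'R)-3-[(tert-butyldimethylsilyl)oxy]-3'-hydroxy-8-oxo-7,8-dihydro-β,ε-caroten-19-yl dodecanoate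
Product: 24 (3R,3'R,6'R)-3,3'-dihydroxy-8-oxo-7,8-dihydro-β,ε-caroten-19-yl dodecanoate (CNP0415583.1)
Conditions: HF·pyridine, pyridine, THF, 0 °C → rt
Reagents that add atoms: none
Why: Fluoride-driven desilylation under pyridine-buffered conditions cleaves the secondary TBS ether and leaves the laurate, the allylic alcohol, the β,γ-unsaturated ketone and the polyene intact.

## Compound list

1 | (4R,6R)-4-hydroxy-2,2,6-trimethylcyclohexan-1-one ((4R,6R)-actinol) | O=C1[C@H](C)C[C@@H](O)CC1(C)C | starting material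
2 | (4R,6R)-4-[(tert-butyldimethylsilyl)oxy]-2,2,6-trimethylcyclohexan-1-one | O=C1[C@H](C)C[C@@H](O[Si](C)(C)C(C)(C)C)CC1(C)C | intermediate
3 | tert-butyldimethyl{[(1R,3R)-3,5,5-trimethyl-4-methylidenecyclohexyl]oxy}silane | C=C1[C@H](C)C[C@@H](O[Si](C)(C)C(C)(C)C)CC1(C)C | intermediate
4 | tert-butyl{[(1R)-4-(chloromethyl)-3,5,5-trimethylcyclohex-3-en-1-yl]oxy}dimethylsilane | ClCC1=C(C)C[C@@H](O[Si](C)(C)C(C)(C)C)CC1(C)C | intermediate
5 | furan-3-ylmethanol (3-furanmethanol) | OCc1ccoc1 | starting material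
6 | dodecanoyl chloride (lauroyl chloride) | CCCCCCCCCCCC(=O)Cl | starting material
7 | lithium (2-lithiofuran-3-yl)methoxide (C,O-dilithio-3-furanmethanol) | [Li]OCc1ccoc1[Li] | intermediate
8 | lithium [2-({(4R)-4-[(tert-butyldimethylsilyl)oxy]-2,6,6-trimethylcyclohex-1-en-1-yl}methyl)furan-3-yl]methoxide | [Li]OCc1ccoc1CC2=C(C)C[C@@H](O[Si](C)(C)C(C)(C)C)CC2(C)C | intermediate
9 | [2-({(4R)-4-[(tert-butyldimethylsilyl)oxy]-2,6,6-trimethylcyclohex-1-en-1-yl}methyl)furan-3-yl]methyl dodecanoate | CCCCCCCCCCCC(=O)OCc1ccoc1CC2=C(C)C[C@@H](O[Si](C)(C)C(C)(C)C)CC2(C)C | intermediate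
10 | (2Z)-2-({(4R)-4-[(tert-butyldimethylsilyl)oxy]-2,6,6-trimethylcyclohex-1-en-1-yl}acetyl)-4-oxobut-2-en-1-yl dodecanoate (cis-enedione) | CCCCCCCCCCCC(=O)OC/C(=C/C=O)C(=O)CC1=C(C)C[C@@H](O[Si](C)(C)C(C)(C)C)CC1(C)C | intermediate
11 | (2E)-2-({(4R)-4-[(tert-butyldimethylsilyl)oxy]-2,6,6-trimethylcyclohex-1-en-1-yl}acetyl)-4-oxobut-2-en-1-yl dodecanoate (trans-enedione, C15 keto-enal) | CCCCCCCCCCCC(=O)OC\C(=C/C=O)C(=O)CC1=C(C)C[C@@H](O[Si](C)(C)C(C)(C)C)CC1(C)C | intermediate
12 | (3E)-4-[(1R)-2,6,6-trimethylcyclohex-2-en-1-yl]but-3-en-2-one ((R)-α-ionone) | CC(=O)/C=C/[C@H]1C(C)=CCCC1(C)C | starting material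
13 | (4E)-3-methyl-5-[(1R)-2,6,6-trimethylcyclohex-2-en-1-yl]penta-1,4-dien-3-ol (both carbinol epimers) | C=CC(C)(O)/C=C/[C@H]1C(C)=CCCC1(C)C | intermediate
14 | (4R)-4-[(1E)-3-hydroxy-3-methylpenta-1,4-dien-1-yl]-3,5,5-trimethylcyclohex-2-en-1-one (both carbinol epimers) | C=CC(C)(O)/C=C/[C@H]1C(C)=CC(=O)CC1(C)C | intermediate
15 | (1R,4R)-4-[(1E)-3-hydroxy-3-methylpenta-1,4-dien-1-yl]-3,5,5-trimethylcyclohex-2-en-1-ol (both tertiary carbinol epimers) | C=CC(C)(O)/C=C/[C@H]1C(C)=C[C@H](O)CC1(C)C | intermediate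
16 | {(2E,4E)-5-[(1R,4R)-4-hydroxy-2,6,6-trimethylcyclohex-2-en-1-yl]-3-methylpenta-2,4-dien-1-yl}triphenylphosphonium bromide | [Br-].c1ccccc1[P+](c2ccccc2)(c3ccccc3)C/C=C(C)/C=C/[C@H]4C(C)=C[C@H](O)CC4(C)C | intermediate
17 | (2E,4E,6E)-2,7-dimethylocta-2,4,6-trienedial (C10 dialdehyde) | O=C/C(C)=C/C=C/C=C(C)/C=O | starting material
18 | ylide of 16, (2E,4E)-5-[(1R,4R)-4-hydroxy-2,6,6-trimethylcyclohex-2-en-1-yl]-3-methylpenta-2,4-dien-1-ylidene(triphenyl)phosphorane | c1ccccc1[P+](c2ccccc2)(c3ccccc3)[CH-]/C=C(C)/C=C/[C@H]4C(C)=C[C@H](O)CC4(C)C | intermediate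
19 | (2E,4E,6E,8E,10E,12E)-13-[(1R,4R)-4-hydroxy-2,6,6-trimethylcyclohex-2-en-1-yl]-2,7,11-trimethyltrideca-2,4,6,8,10,12-hexaenal | O=C/C(C)=C/C=C/C=C(C)/C=C/C=C(C)/C=C/[C@H]1C(C)=C[C@H](O)CC1(C)C | intermediate
20 | (2E,4E,6E,8E,10E,12E)-13-[(1R,4R)-4-hydroxy-2,6,6-trimethylcyclohex-2-en-1-yl]-2,7,11-trimethyltrideca-2,4,6,8,10,12-hexaen-1-ol | OC/C(C)=C/C=C/C=C(C)/C=C/C=C(C)/C=C/[C@H]1C(C)=C[C@H](O)CC1(C)C | intermediate
21 | {(2E,4E,6E,8E,10E,12E)-13-[(1R,4R)-4-hydroxy-2,6,6-trimethylcyclohex-2-en-1-yl]-2,7,11-trimethyltrideca-2,4,6,8,10,12-hexaen-1-yl}triphenylphosphonium bromide | [Br-].c1ccccc1[P+](c2ccccc2)(c3ccccc3)C/C(C)=C/C=C/C=C(C)/C=C/C=C(C)/C=C/[C@H]4C(C)=C[C@H](O)CC4(C)C | intermediate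
22 | ylide of 21, (2E,4E,6E,8E,10E,12E)-13-[(1R,4R)-4-hydroxy-2,6,6-trimethylcyclohex-2-en-1-yl]-2,7,11-trimethyltrideca-2,4,6,8,10,12-hexaen-1-ylidene(triphenyl)phosphorane | c1ccccc1[P+](c2ccccc2)(c3ccccc3)[CH-]/C(C)=C/C=C/C=C(C)/C=C/C=C(C)/C=C/[C@H]4C(C)=C[C@H](O)CC4(C)C | intermediate
23 | (3R,3'R,6'R)-3-[(tert-butyldimethylsilyl)oxy]-3'-hydroxy-8-oxo-7,8-dihydro-β,ε-caroten-19-yl dodecanoate | CCCCCCCCCCCC(=O)OC\C(=C/C=C/C(C)=C/C=C/C=C(C)/C=C/C=C(C)/C=C/[C@H]1C(C)=C[C@H](O)CC1(C)C)C(=O)CC1=C(C)C[C@@H](O[Si](C)(C)C(C)(C)C)CC1(C)C | intermediate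
24 | (3R,3'R,6'R)-3,3'-dihydroxy-8-oxo-7,8-dihydro-β,ε-caroten-19-yl dodecanoate (siphonaxanthin 19-laurate, CNP0415583.1) | CCCCCCCCCCCC(=O)OC\C(=C/C=C/C(C)=C/C=C/C=C(C)/C=C/C=C(C)/C=C/[C@H]1C(C)=C[C@H](O)CC1(C)C)C(=O)CC1=C(C)C[C@@H](O)CC1(C)C | target

## Step count and risks

Total step count: 14 (steps 1–5 for the β half, steps 6–12 for the ε half, steps 13–14 for union and deprotection).
Longest linear sequence: 9 steps (steps 6–14, from (R)-α-ionone).

The three steps most likely to fail: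

Step 4. The furyl carbanion may react sluggishly at the neopentyl-like allylic chloride or cause elimination. The fallback sets out from 4 and 7 and comes back to the route at 9. It replaces the uncatalysed SN2 alkylation by a palladium-catalysed allyl–furyl cross-coupling, with furan C2 still the latent acyl carbon. Dianion 7 is stannylated on carbon with Bu3SnCl to give lithium [2-(tributylstannyl)furan-3-yl]methoxide F1. This is acylated in the same flask with 6 to give [2-(tributylstannyl)furan-3-yl]methyl dodecanoate F2. Stille coupling of F2 with 4 (Pd2(dba)3, AsPh3, NMP, 50 °C) then gives 9: zerovalent palladium ionizes the chloride to a π-allyl complex that takes the furyl group at its unhindered CH2 terminus.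

Step 5. NBS may also attack the tetrasubstituted ring alkene. The fallback sets out from 9 and comes back to the route at 10. It replaces electrophilic bromination and hydrolysis by a pericyclic photo-oxygenation. Singlet oxygen (O2, tetraphenylporphyrin, visible light, CH2Cl2, −78 °C) adds [4+2] across the furan, which reacts faster than the hindered alkene does in an ene reaction. The product is the endoperoxide {1-({(4R)-4-[(tert-butyldimethylsilyl)oxy]-2,6,6-trimethylcyclohex-1-en-1-yl}methyl)-2,3,7-trioxabicyclo[2.2.1]hept-5-en-6-yl}methyl dodecanoate F3. Me2S reduces it in the same flask to cis-enedione 10, and the iodine equilibration to 11 follows as before.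

Step 13. The ylide may add in conjugate fashion to the doubly activated alkene of 11 and expel laurate (SN2'), or the ester may suffer under the conditions. The fallback sets out from 8 and comes back to the route at 24. It carries C19 as a silyl ether, a far poorer leaving group, and puts the laurate on last.
- Alkoxide 8 is quenched with TBSCl instead of 6 to give tert-butyl{[(1R)-4-[(3-{[(tert-butyldimethylsilyl)oxy]methyl}furan-2-yl)methyl]-3,5,5-trimethylcyclohex-3-en-1-yl]oxy}dimethylsilane F4.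
- NBS opening as in step 5 gives (2Z)-3-{[(tert-butyldimethylsilyl)oxy]methyl}-5-{(4R)-4-[(tert-butyldimethylsilyl)oxy]-2,6,6-trimethylcyclohex-1-en-1-yl}-4-oxopent-2-enal F5.
- Iodine equilibration gives (2E)-3-{[(tert-butyldimethylsilyl)oxy]methyl}-5-{(4R)-4-[(tert-butyldimethylsilyl)oxy]-2,6,6-trimethylcyclohex-1-en-1-yl}-4-oxopent-2-enal F6.
- Wittig reaction of F6 with ylide 22 under the conditions of step 13 gives 3,19-bis-O-(tert-butyldimethylsilyl)siphonaxanthin F7.
- HF·pyridine removes both silyl groups to give siphonaxanthin F8.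
- Immobilized Candida antarctica lipase B with vinyl laurate (toluene, 40 °C) acylates only the primary allylic 19-hydroxyl of F8 and delivers 24.

Further compounds
F1 | step 4 | lithium [2-(tributylstannyl)furan-3-yl]methoxide | [Li]OCc1ccoc1[Sn](CCCC)(CCCC)CCCC
F2 | step 4 | [2-(tributylstannyl)furan-3-yl]methyl dodecanoate | CCCCCCCCCCCC(=O)OCc1ccoc1[Sn](CCCC)(CCCC)CCCC
F3 | step 5 | {1-({(4R)-4-[(tert-butyldimethylsilyl)oxy]-2,6,6-trimethylcyclohex-1-en-1-yl}methyl)-2,3,7-trioxabicyclo[2.2.1]hept-5-en-6-yl}methyl dodecanoate | CCCCCCCCCCCC(=O)OCC1=CC2OOC1(O2)CC3=C(C)C[C@@H](O[Si](C)(C)C(C)(C)C)CC3(C)C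
F4 | step 13 | tert-butyl{[(1R)-4-[(3-{[(tert-butyldimethylsilyl)oxy]methyl}furan-2-yl)methyl]-3,5,5-trimethylcyclohex-3-en-1-yl]oxy}dimethylsilane | CC(C)(C)[Si](C)(C)OCc1ccoc1CC2=C(C)C[C@@H](O[Si](C)(C)C(C)(C)C)CC2(C)C
F5 | step 13 | (2Z)-3-{[(tert-butyldimethylsilyl)oxy]methyl}-5-{(4R)-4-[(tert-butyldimethylsilyl)oxy]-2,6,6-trimethylcyclohex-1-en-1-yl}-4-oxopent-2-enal | CC(C)(C)[Si](C)(C)OC/C(=C/C=O)C(=O)CC1=C(C)C[C@@H](O[Si](C)(C)C(C)(C)C)CC1(C)C
F6 | step 13 | (2E)-3-{[(tert-butyldimethylsilyl)oxy]methyl}-5-{(4R)-4-[(tert-butyldimethylsilyl)oxy]-2,6,6-trimethylcyclohex-1-en-1-yl}-4-oxopent-2-enal | CC(C)(C)[Si](C)(C)OC\C(=C/C=O)C(=O)CC1=C(C)C[C@@H](O[Si](C)(C)C(C)(C)C)CC1(C)C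
F7 | step 13 | (3R,3'R,6'R)-3,19-bis[(tert-butyldimethylsilyl)oxy]-3'-hydroxy-7,8-dihydro-β,ε-caroten-8-one | CC(C)(C)[Si](C)(C)OC\C(=C/C=C/C(C)=C/C=C/C=C(C)/C=C/C=C(C)/C=C/[C@H]1C(C)=C[C@H](O)CC1(C)C)C(=O)CC1=C(C)C[C@@H](O[Si](C)(C)C(C)(C)C)CC1(C)C
F8 | step 13 | (3R,3'R,6'R)-3,19,3'-trihydroxy-7,8-dihydro-β,ε-caroten-8-one (siphonaxanthin) | OC\C(=C/C=C/C(C)=C/C=C/C=C(C)/C=C/C=C(C)/C=C/[C@H]1C(C)=C[C@H](O)CC1(C)C)C(=O)CC1=C(C)C[C@@H](O)CC1(C)C
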